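**Plan** (labdane numbering: ring A = C1–C5/C10, ring B = C5–C10, side chain C11–C15)

- Retrosynthesis cuts first the malonyl C–O bond at C15, then the C11–C12 σ bond between the exocyclic CH2 on C9 of ring B and the allylic CH2 next to C13=C14. This gives a C15 drimane half and a C5 prenyl half.
- Enabling feature: C12 is allylic to the C13(Me)=C14 alkene, and C11 is the carbinol carbon of drim-7-en-11-ol, so both are natively electrophilic carbons. C11 is reversed in polarity (C–I to C–Mg) and joined to C12 of an (E)-allylic bromide under copper catalysis.
- Forward: the trans-decalin with its C7=C8 alkene is taken intact as (−)-drimenol 1 and converted to iodide 2. Prenyl acetate 3 gives (E)-hydroxy acetate 4, then bromide 5. Iodide 2 (as Grignard reagent 6) and 5 are coupled to the C20 acetate 7, which gives alcohol 8 and then the hydrogen malonate 9.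
- Stereochemistry: C5, C9 and C10 (5S,9S,10S; 5α-H, 9α-H, 10β-Me) come from 1 and are never a reacting centre. The 13E geometry is set by the E-selective SeO2 oxidation of 3 and carried through steps that do not touch the alkene.

Key step: step 4

Assumption: (−)-drimenol (drim-7-en-11-ol) is bought as a catalogue chiral-pool natural product.

**Step 1**
Reactants: 1 (−)-drimenol
Product: 2 11-iododrim-7-ene
Conditions: PPh3, I2, imidazole, toluene, rt → 70 °C
Reagents that add atoms: iodine, II
Why: Garegg–Samuelsson iodination, in which the alkoxyphosphonium ion of the primary C11–OH is displaced by iodide in an SN2 step in a non-ionising, imidazole-buffered medium, so no cation arises next to C7=C8 and C5, C9 and C10 are untouched.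

**Step 2**
Reactants: 3 prenyl acetate
Product: 4 (E)-4-hydroxy-3-methylbut-2-en-1-yl acetate
Conditions: SeO2 (0.3 equiv), t-BuOOH (3 equiv), CH2Cl2, 0 °C → rt
Reagents that add atoms: tert-butyl hydroperoxide, CC(C)(C)OO (source of the new oxygen atom, relayed through catalytic selenium dioxide, O=[Se]=O)
Why: Sharpless–Umbreit catalytic SeO2 allylic hydroxylation (ene reaction, then [2,3]-shift of the allylseleninic acid) should oxidise only the methyl group trans to the CH2OAc chain, which fixes the E geometry of the future C13=C14 bond.

**Step 3**
Reactants: 4 (E)-4-hydroxy-3-methylbut-2-en-1-yl acetate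
Product: 5 (E)-4-bromo-3-methylbut-2-en-1-yl acetate
Conditions: PBr3 (0.4 equiv), Et2O, −10 → 0 °C
Reagents that add atoms: phosphorus tribromide, BrP(Br)Br
Why: Bromination of a primary allylic alcohol with PBr3 at low temperature should proceed by SN2 displacement of the phosphite ester without allylic transposition, so the E alkene and the acetate are kept.

**Step 4**
Reactants: 2 11-iododrim-7-ene; 5 (E)-4-bromo-3-methylbut-2-en-1-yl acetate
Product: 7 labda-7,13E-dien-15-yl acetate, via drimenylmagnesium iodide 6 (not isolated)
Conditions: Mg turnings (I2-activated), Et2O, reflux; then 5 (1.3 equiv), Li2CuCl4 (5 mol %), THF, −78 → 0 °C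
Reagents that add atoms: none
Why: Magnesium insertion turns the electrophilic C11 of 2 into the nucleophile 6 (polarity reversal), which forms a dialkylcuprate with catalytic Li2CuCl4; the cuprate adds oxidatively to the allylic C12–Br bond of 5, and reductive elimination from the σ-allylcopper(III) species makes the C11–C12 bond. The closest known reaction type is the Kochi–Schlosser copper-catalysed coupling of alkyl Grignard reagents with allylic halides, as used for head-to-tail joining of isoprenoid chains with C5 halo-acetates. No ring is closed and no stereocentre is formed; C5, C9 and C10 are spectators, and the organomagnesium, unlike a C11 radical or cation, has no drive to rearrange through the C7=C8 bond. The step needs attack at C12 rather than C14 (α over γ), retention of the 13E geometry, and reaction at C–Br in preference to the acetate C=O and the allylic C15–OAc. α-Attack should be secured by the cuprate regime (THF, Li2CuCl4, brisk addition) and by the bulk of the β-branched drimenyl group, which disfavours bond formation at the substituted C14, while the short-lived σ-allylcopper keeps the E geometry. The bromide should react at −78 to −20 °C far faster than either ester function, and 5 is used in excess so that no Grignard reagent remains to attack product 7.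

**Step 5**
Reactants: 7 labda-7,13E-dien-15-yl acetate
Product: 8 labda-7,13E-dien-15-ol
Conditions: K2CO3 (cat.), MeOH, rt
Reagents that add atoms: none
Why: Base-catalysed transesterification (Zemplén-type methanolysis) should cleave the primary allylic acetate at room temperature without touching either alkene or the ring stereocentres.

**Step 6**
Reactants: 8 labda-7,13E-dien-15-ol
Product: 9 labda-7,13E-dien-15-yl hydrogen malonate (target)
Conditions: Meldrum's acid (1.2 equiv), toluene, 100 °C
Reagents that add atoms: Meldrum's acid (2,2-dimethyl-1,3-dioxane-4,6-dione), CC1(C)OC(=O)CC(=O)O1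
Why: Thermal alcoholysis of Meldrum's acid, in which the primary allylic alcohol opens the dioxanedione at one acyl carbon with loss of acetone, should give the malonic half-ester directly, with no protecting group, base or strong acid that could ionise the allylic ester, and below the temperature of half-ester decarboxylation.

**Compound list**

1 | (−)-drimenol, [(1S,4aS,8aS)-2,5,5,8a-tetramethyl-1,4,4a,5,6,7,8,8a-octahydronaphthalen-1-yl]methanol | CC1=CC[C@H]2C(C)(C)CCC[C@]2(C)[C@H]1CO | starting material
2 | 11-iododrim-7-ene, (1S,4aS,8aS)-1-(iodomethyl)-2,5,5,8a-tetramethyl-1,4,4a,5,6,7,8,8a-octahydronaphthalene | CC1=CC[C@H]2C(C)(C)CCC[C@]2(C)[C@H]1CI | intermediate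
3 | prenyl acetate, 3-methylbut-2-en-1-yl acetate | CC(C)=CCOC(C)=O | starting material
4 | (E)-4-hydroxy-3-methylbut-2-en-1-yl acetate | OC/C(C)=C/COC(C)=O | intermediate
5 | (E)-4-bromo-3-methylbut-2-en-1-yl acetate | BrC/C(C)=C/COC(C)=O | intermediate
6 | drimenylmagnesium iodide, iodo{[(1S,4aS,8aS)-2,5,5,8a-tetramethyl-1,4,4a,5,6,7,8,8a-octahydronaphthalen-1-yl]methyl}magnesium | CC1=CC[C@H]2C(C)(C)CCC[C@]2(C)[C@H]1C[Mg]I | intermediate
7 | labda-7,13E-dien-15-yl acetate, (2E)-3-methyl-5-[(1S,4aS,8aS)-2,5,5,8a-tetramethyl-1,4,4a,5,6,7,8,8a-octahydronaphthalen-1-yl]pent-2-en-1-yl acetate | CC1=CC[C@H]2C(C)(C)CCC[C@]2(C)[C@H]1CC/C(C)=C/COC(C)=O | intermediate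
8 | labda-7,13E-dien-15-ol, (2E)-3-methyl-5-[(1S,4aS,8aS)-2,5,5,8a-tetramethyl-1,4,4a,5,6,7,8,8a-octahydronaphthalen-1-yl]pent-2-en-1-ol | CC1=CC[C@H]2C(C)(C)CCC[C@]2(C)[C@H]1CC/C(C)=C/CO | intermediate
9 | labda-7,13E-dien-15-yl hydrogen malonate, 3-{[(2E)-3-methyl-5-[(1S,4aS,8aS)-2,5,5,8a-tetramethyl-1,4,4a,5,6,7,8,8a-octahydronaphthalen-1-yl]pent-2-en-1-yl]oxy}-3-oxopropanoic acid | CC1=CC[C@H]2C(C)(C)CCC[C@]2(C)[C@H]1CC/C(C)=C/COC(=O)CC(=O)O | target

**Totals**

Total step count: 6
Longest linear sequence: 5 steps (3 → 4 → 5 → 7 → 8 → 9); the drimane branch (1 → 2) joins at step 4.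

**Steps most likely to fail**

Step 4. Possible failures are Wurtz-type self-coupling during magnesium insertion, bond formation at C14 instead of C12 (γ-attack), and addition of the Grignard reagent to the acetate carbonyl. The fallback sets out from 2, uses 5, and comes back to the route at 8. It replaces the organomagnesium by a sulfone-stabilised carbanion at C11 (Julia-type alkylation). Iodide 2 is heated with sodium benzenesulfinate in DMF at 80 °C to give drimenyl phenyl sulfone F1. Deprotonation with n-BuLi in THF at −78 °C and alkylation with 5 gives 11-(phenylsulfonyl)labda-7,13E-dien-15-yl acetate F2, as C11 epimers that are both carried on. Methanolysis with K2CO3 in MeOH gives 11-(phenylsulfonyl)labda-7,13E-dien-15-ol F3. Reductive desulfonylation with Na/Hg and Na2HPO4 in MeOH at −20 °C removes the helper group and the C11 stereocentre and gives 8.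

Step 1. Possible failures are slow displacement at the β-branched C11, which would let elimination or participation of the C7=C8 π bond (homoallyl to cyclopropylcarbinyl rearrangement) compete. The fallback sets out from 1 and comes back at 2. It separates activation from displacement: MsCl and Et3N in CH2Cl2 at 0 °C give drimenyl methanesulfonate F4, which is displaced in a Finkelstein step (NaI, 2-butanone, reflux), where a high iodide concentration in a weakly ionising solvent should enforce the SN2 path.

Step 2. Possible failures are over-oxidation to the enal and incomplete conversion, giving a mixture of oxidation levels. The fallback sets out from 3 and comes back at 4. Oxidation is driven on purpose to the aldehyde level with stoichiometric SeO2 in refluxing dioxane to give (E)-4-acetoxy-2-methylbut-2-enal F5. 1,2-Reduction under Luche conditions (NaBH4, CeCl3·7H2O, MeOH, 0 °C) then returns 4 with the E geometry unchanged.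

**Further compounds**

F1 | step 4 | drimenyl phenyl sulfone, 11-(phenylsulfonyl)drim-7-ene | CC1=CC[C@H]2C(C)(C)CCC[C@]2(C)[C@H]1CS(=O)(=O)c1ccccc1
F2 | step 4 | 11-(phenylsulfonyl)labda-7,13E-dien-15-yl acetate (C11 epimers) | CC1=CC[C@H]2C(C)(C)CCC[C@]2(C)[C@H]1C(C/C(C)=C/COC(C)=O)S(=O)(=O)c1ccccc1
F3 | step 4 | 11-(phenylsulfonyl)labda-7,13E-dien-15-ol (C11 epimers) | CC1=CC[C@H]2C(C)(C)CCC[C@]2(C)[C@H]1C(C/C(C)=C/CO)S(=O)(=O)c1ccccc1
F4 | step 1 | drimenyl methanesulfonate | CC1=CC[C@H]2C(C)(C)CCC[C@]2(C)[C@H]1COS(C)(=O)=O
F5 | step 2 | (E)-4-acetoxy-2-methylbut-2-enal | O=C/C(C)=C/COC(C)=O
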